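4 questions are put to this flask; its equations, charge and conventions stand here.

    Z + X ⇌ D + E (K1 = 1.9, k1 = 0.070 L mol⁻¹ s⁻¹)
    E + X ⇌ D + G (K2 = 0.96, k2 = 0.043 L mol⁻¹ s⁻¹)
    Z ⇌ L (K3 = 0.28, k3 = 0.012 s⁻¹)

Z 0.10 M; X 0.900 equiv (fed, over 2.5 min); time 2.5 h

1. which holds at 2.5 h: what has brought the reaction to rest, or that it has not come to rest (forward and back rates have come level / it is still moving / X has run out first / all of Z has reacted)
2. how much of the Z has reacted by 2.5 h
3. how much E there is at 2.5 h, in percent of the Z charged
4. how much G there is at 2.5 h, in percent of the Z charged

- the reaction counts as stopped when no species that holds the Z changes by six tenths of a point or more over the second half of the time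
- what has gone from Z into another species counts as reacted, even if it can come back
- run time (flask): 2.5 h

- In the first instants, while X is fed over 2.5 min, Z and L exchange with a relaxation half-life of 0.211 min. This is shorter than the 1.8 min forward half-life of Z in the step Z + X, reckoned as if the whole charge of X were there, so Z and L can be reckoned as one pool, a pre-equilibrium, of which 78.1% stands as Z.
- In the middle, Z + X draws on that free share, which stretches its forward half-life on the pool to about 2.35 min, with X taken as wholly present. The step E + X follows with a forward half-life of 3.0 min, and both times are short against 2.5 h.
- Towards the end, what is about to matter is a balance, not a clock. Seen from the pool, the step Z + X has the apparent constant [D][E]/([X]([Z]+[L])), equal to its own constant divided by one plus the constant of Z ⇌ L: 1.48.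
- The own reckoning by hand sets the step E + X aside, so each D formed is one E formed, one X gone and one unit out of the pool. Solving that balance gives E at 52.0% of the Z charged, and the reckoning goes no further: E + X then draws on this E, so E must end lower and G must appear.
- The forecast says forward and back rates have come level, with 59.5% reacted, E 33.9% and G 14.3%: “I therefore took the end state from the equilibrium constants and the mass balances”. Its E differs from the own figure, which is E with the step E + X set aside.
- The simulation gives forward and back rates have come level, with 59.5% reacted, E 33.9% and G 14.3%, so the forecast holds. Ten times the time adds nothing to the conversion, so this flask is read by its constants.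
- Two back steps acting together are part of what holds the conversion at 59.5%: without D + E → Z + X it reaches 91.6%, and without L → Z it reaches >99.9%. The back step D + G → E + X is a further part, and it keeps E at 33.9%, against 2.40% without it. At 2.50 h the quotient of this flask reads 1.48, level with the apparent constant.
- In the neighbour flask with 0.230 equiv of X, the same constant with E + X set aside gives [D] = 0.0197 M. The simulation of that neighbour flask gives 0.0203 M, with G at 2.07%.

(The rate constants belong to no real substance; the rest is arithmetic.)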